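**Plan**

- Retrosynthesis: the two phenols come last from aryl carbamates; the C4 methylene comes from a C4 ketone; ring C is cut at C3–C4 to a racemic open-chain bis-electrophile (C4 as the aroyl chloride of ring A, C3 as a secondary benzylic chloride); the O1–C2 ether is cut to a ring-A salicylaldehyde and a ring-B α-chloroketone; ring B loses its prenyl (C3') and chloroacetyl (C1') groups by two directed ortho-metalations.
- Forward: the ring-A and ring-B fragments are made separately and joined through the O1–C2 ether; the chain is adjusted (C4: CHO → COCl; C3: C=O → CHCl); ring C is then closed by forming C3–C4, and C4 is deoxygenated.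
- Enabling feature: C3 is benzylic to ring B, so its C–Cl bond gives the same planar, ring-B-stabilised radical from either enantiomer; C4 is bonded to ring A, so it can be carried as an aroyl chloride. Two electrophilic carbons are thus united reductively at nickel.
- Stereochemistry: the only stereocentre (C3, R) is set in that ring closure by a chiral bis(oxazoline)–nickel catalyst, enantioconvergently. The later steps avoid base and enolisation at C3.

Key step: step 10

Assumption: the sense of induction of the bis(oxazoline) ligand in a ring-closing acyl–benzyl coupling cannot be read from the open-chain cases; the ligand enantiomer that gives the (3R) ketone is to be chosen from a first run.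

**Route**

Step 1
Reactants: 1 3-methoxyphenol; 2 N,N-diethylcarbamoyl chloride
Product: 3 3-methoxyphenyl N,N-diethylcarbamate
Conditions: K2CO3, MeCN, reflux
Reagents that add atoms: N,N-diethylcarbamoyl chloride (2), CCN(CC)C(=O)Cl
Why: O-carbamoylation of the phenoxide (acyl substitution) installs the group that directs both later ortho-metalations, masks the future 2'-OH and lowers the donor strength of that oxygen.

Step 2
Reactants: 3 3-methoxyphenyl N,N-diethylcarbamate; 4 prenyl bromide
Product: 6 3-methoxy-2-(3-methylbut-2-en-1-yl)phenyl N,N-diethylcarbamate, via aryllithium 5 (not isolated)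
Conditions: s-BuLi, TMEDA, THF, −78 °C; then 4, −78 → −30 °C
Reagents that add atoms: prenyl bromide (4), CC(C)=CCBr
Why: Directed ortho-metalation removes the proton between OCONEt2 and OMe under the joint direction of both groups, below the onset of the anionic Fries shift, and SN2 alkylation by the primary allylic bromide fixes the prenyl group at the future C3'.

Step 3
Reactants: 6 3-methoxy-2-(3-methylbut-2-en-1-yl)phenyl N,N-diethylcarbamate; 7 2-chloro-N-methoxy-N-methylacetamide
Product: 10 6-(chloroacetyl)-3-methoxy-2-(3-methylbut-2-en-1-yl)phenyl N,N-diethylcarbamate, via aryllithium 8 (not isolated), via lithium hemiaminal alkoxide 9 (not isolated)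
Conditions: s-BuLi, TMEDA, THF, −78 °C; then 7, −78 → −40 °C; H2O
Reagents that add atoms: 2-chloro-N-methoxy-N-methylacetamide (7), CON(C)C(=O)CCl
Why: A second directed ortho-metalation at the only remaining position ortho to the carbamate (kinetic ring lithiation should be preferred over the benzylic-allylic CH2 at −78 °C) is followed by a Weinreb ketone synthesis, whose chelated tetrahedral adduct prevents over-addition and releases the α-chloroketone on work-up.

Step 4
Reactants: 11 2,4,6-trihydroxybenzaldehyde; 2 N,N-diethylcarbamoyl chloride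
Product: 12 4-formyl-3,5-dihydroxyphenyl N,N-diethylcarbamate
Conditions: K2CO3 (1 equiv), 2 (1 equiv), acetone, 0 °C → rt
Reagents that add atoms: N,N-diethylcarbamoyl chloride (2), CCN(CC)C(=O)Cl
Why: Chemoselective O-acylation should occur at the 4-OH, which is para to the formyl group, the most acidic, and the only hydroxyl not hydrogen-bonded to the carbonyl.

Step 5
Reactants: 12 4-formyl-3,5-dihydroxyphenyl N,N-diethylcarbamate; 13 iodomethane
Product: 14 4-formyl-3-hydroxy-5-methoxyphenyl N,N-diethylcarbamate
Conditions: K2CO3 (1.1 equiv), MeI (1.05 equiv), acetone, rt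
Reagents that add atoms: iodomethane (13), CI
Why: Williamson O-methylation of one of two equivalent ortho-hydroxyls should stop after one methyl, because the remaining hydroxyl is then locked in a hydrogen bond to the formyl group.

Step 6
Reactants: 14 4-formyl-3-hydroxy-5-methoxyphenyl N,N-diethylcarbamate; 10 6-(chloroacetyl)-3-methoxy-2-(3-methylbut-2-en-1-yl)phenyl N,N-diethylcarbamate
Product: 15 keto aldehyde: 4-formyl-3-methoxy-5-{2-[2-(diethylcarbamoyloxy)-4-methoxy-3-prenylphenyl]-2-oxoethoxy}phenyl N,N-diethylcarbamate
Conditions: K2CO3, NaI (cat.), DMF, rt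
Reagents that add atoms: none
Why: Williamson ether synthesis (SN2 at the α-keto CH2 with iodide catalysis) forms the O1–C2 bond, and room temperature with a weak base holds back the Rap–Stoermer aldol closure to a benzofuran.

Step 7
Reactants: 15 keto aldehyde; 16 sodium chlorite
Product: 17 keto acid: 4-(diethylcarbamoyloxy)-2-{2-[2-(diethylcarbamoyloxy)-4-methoxy-3-prenylphenyl]-2-oxoethoxy}-6-methoxybenzoic acid
Conditions: NaClO2, NaH2PO4, 2-methyl-2-butene (large excess), t-BuOH/THF/H2O, 0 °C → rt
Reagents that add atoms: sodium chlorite (16), [Na+].[O-]Cl=O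
Why: Pinnick oxidation converts only the aldehyde to the acid, and the excess alkene scavenger intercepts hypochlorous acid so that the prenyl group and the electron-rich rings are not chlorinated.

Step 8
Reactants: 17 keto acid
Product: 18 racemic hydroxy acid: 4-(diethylcarbamoyloxy)-2-{2-[2-(diethylcarbamoyloxy)-4-methoxy-3-prenylphenyl]-2-hydroxyethoxy}-6-methoxybenzoic acid
Conditions: NaBH4 (3 equiv), THF/MeOH, −20 → 0 °C; aq citric acid
Reagents that add atoms: none
Why: Borohydride 1,2-reduction of the α-aryloxy aryl ketone leaves the carboxylate untouched and needs no stereocontrol, because step 10 erases this centre in a radical; the cold protic medium should suppress O→O carbamoyl migration to the new alkoxide.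

Step 9
Reactants: 18 racemic hydroxy acid; 19 1-chloro-N,N,2-trimethylprop-1-en-1-amine
Product: 20 racemic chloro acid chloride: 2-{2-chloro-2-[2-(diethylcarbamoyloxy)-4-methoxy-3-prenylphenyl]ethoxy}-4-(diethylcarbamoyloxy)-6-methoxybenzoyl chloride
Conditions: 19 (2.1 equiv), CH2Cl2, 0 °C → rt, 18 added to 19; volatiles removed, crude used at once
Reagents that add atoms: 1-chloro-N,N,2-trimethylprop-1-en-1-amine (19), CC(C)=C(Cl)N(C)C
Why: The α-chloroenamine turns the acid into the acid chloride and the benzylic alcohol into the chloride (deoxychlorination through an imidate) without free HCl, so prenyl and carbamates are safe, and inverse addition to excess reagent should keep the hydroxy acid chloride from closing to the seven-membered lactone.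

Step 10
Reactants: 20 racemic chloro acid chloride
Product: 21 (3R)-3-[2-(diethylcarbamoyloxy)-4-methoxy-3-prenylphenyl]-5-methoxy-4-oxochroman-7-yl N,N-diethylcarbamate
Conditions: NiCl2(dme) (15 mol %), Ph-BOX [2,2-bis(4-phenyl-4,5-dihydrooxazol-2-yl)propane] (18 mol %, single enantiomer chosen for the 3R configuration of 21), Mn powder (3 equiv), 2,6-dimethylbenzoic acid (0.75 equiv), 3 Å MS, DMA/THF 3:7, 20 °C, slow addition of 20 to 0.01 M
Reagents that add atoms: none
Why: Proposed new method: zerovalent nickel (from NiCl2(dme), the bis(oxazoline) and Mn) inserts into the aroyl C–Cl bond of ring A, while a monovalent nickel species abstracts chlorine from C3 to give a planar benzylic radical stabilised by ring B, so both enantiomers of 20 pass through the same intermediate; the radical is captured by the tethered acyl nickel centre and C–C reductive elimination from trivalent nickel forms C3–C4, Mn returning the catalyst to its low-valent state. The closest known reaction type is the nickel/bis(oxazoline)-catalysed enantioconvergent reductive acylation of racemic secondary benzylic chlorides with acid chlorides, known between two molecules; the ring-closing variant with an aroyl chloride is the untested part. Ring C closes by radical capture to a seven-membered acyl(benzyl)nickelacycle that contracts on reductive elimination to the six-membered chromanone. The C3 stereocentre is set by the chiral ligand on nickel (catalyst control) at the radical-capture/reductive-elimination stage, independent of the configuration of 20. The step needs ring closure to outrun oligomerisation and benzylic homocoupling (slow addition, high dilution), reductive elimination to outrun β-aryloxide loss and decarbonylation (20 °C), and the α-aryl ketone to keep its configuration (no base, only a weak carboxylic acid additive). The prenyl alkene is geometrically out of reach of the C3 radical, and the aryl carbamates are inert to low-valent nickel at this temperature.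

Step 11
Reactants: 21 (3R)-isoflavanone bis-carbamate
Product: 23 (3R)-3-[2-(diethylcarbamoyloxy)-4-methoxy-3-prenylphenyl]-5-methoxychroman-7-yl N,N-diethylcarbamate, via aluminium alkoxide 22 (not isolated)
Conditions: i-Bu2AlH, CH2Cl2, −78 °C; then Et3SiH (10 equiv), BF3·OEt2, −78 → −30 °C; aq potassium sodium tartrate
Reagents that add atoms: none
Why: Non-basic 1,2-reduction by the aluminium hydride at −78 °C leaves C3 unenolised, and ionic hydrogenation (BF3-assisted SN1 ionisation to the C4 cation stabilised by 5-OMe and O1, then hydride capture from the silane) removes the C4 oxygen without touching C3, the 2'-carbamate blocking pterocarpan closure and the prenyl group being inert to BF3/silane at low temperature.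

Step 12
Reactants: 23 (3R)-isoflavan bis-carbamate
Product: 24 (3R)-3-[2-hydroxy-4-methoxy-3-(3-methylbut-2-en-1-yl)phenyl]-5-methoxy-3,4-dihydro-2H-chromen-7-ol (target)
Conditions: LiAlH4 (excess), THF, reflux; aq potassium sodium tartrate
Reagents that add atoms: none
Why: Hydride cleavage of both aryl carbamates (acyl substitution, the amide fragment being reduced on to the amine) frees 7-OH and 2'-OH without acid, so the ortho-prenylphenol cannot cyclise to a chroman and C3 is untouched.

**Compound list**

1 | 3-methoxyphenol | COc1cccc(O)c1 | starting material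
2 | N,N-diethylcarbamoyl chloride | CCN(CC)C(=O)Cl | starting material
3 | 3-methoxyphenyl N,N-diethylcarbamate | COc1cccc(OC(=O)N(CC)CC)c1 | intermediate
4 | prenyl bromide (1-bromo-3-methylbut-2-ene) | CC(C)=CCBr | starting material
5 | [2-(diethylcarbamoyloxy)-6-methoxyphenyl]lithium | COc1cccc(OC(=O)N(CC)CC)c1[Li] | intermediate (not isolated)
6 | 3-methoxy-2-(3-methylbut-2-en-1-yl)phenyl N,N-diethylcarbamate | COc1cccc(OC(=O)N(CC)CC)c1CC=C(C)C | intermediate
7 | 2-chloro-N-methoxy-N-methylacetamide | CON(C)C(=O)CCl | starting material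
8 | [2-(diethylcarbamoyloxy)-4-methoxy-3-(3-methylbut-2-en-1-yl)phenyl]lithium | [Li]c1ccc(OC)c(CC=C(C)C)c1OC(=O)N(CC)CC | intermediate (not isolated)
9 | lithium 2-chloro-1-[2-(diethylcarbamoyloxy)-4-methoxy-3-prenylphenyl]-1-[methoxy(methyl)amino]ethan-1-olate | [Li]OC(CCl)(N(C)OC)c1ccc(OC)c(CC=C(C)C)c1OC(=O)N(CC)CC | intermediate (not isolated)
10 | 6-(chloroacetyl)-3-methoxy-2-(3-methylbut-2-en-1-yl)phenyl N,N-diethylcarbamate | O=C(CCl)c1ccc(OC)c(CC=C(C)C)c1OC(=O)N(CC)CC | intermediate
11 | 2,4,6-trihydroxybenzaldehyde | O=Cc1c(O)cc(O)cc1O | starting material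
12 | 4-formyl-3,5-dihydroxyphenyl N,N-diethylcarbamate | O=Cc1c(O)cc(OC(=O)N(CC)CC)cc1O | intermediate
13 | iodomethane | CI | starting material
14 | 4-formyl-3-hydroxy-5-methoxyphenyl N,N-diethylcarbamate | O=Cc1c(O)cc(OC(=O)N(CC)CC)cc1OC | intermediate
15 | keto aldehyde: 4-formyl-3-methoxy-5-{2-[2-(diethylcarbamoyloxy)-4-methoxy-3-prenylphenyl]-2-oxoethoxy}phenyl N,N-diethylcarbamate | O=Cc1c(OC)cc(OC(=O)N(CC)CC)cc1OCC(=O)c1ccc(OC)c(CC=C(C)C)c1OC(=O)N(CC)CC | intermediate
16 | sodium chlorite | [Na+].[O-]Cl=O | starting material
17 | keto acid: 4-(diethylcarbamoyloxy)-2-{2-[2-(diethylcarbamoyloxy)-4-methoxy-3-prenylphenyl]-2-oxoethoxy}-6-methoxybenzoic acid | OC(=O)c1c(OC)cc(OC(=O)N(CC)CC)cc1OCC(=O)c1ccc(OC)c(CC=C(C)C)c1OC(=O)N(CC)CC | intermediate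
18 | racemic hydroxy acid: 4-(diethylcarbamoyloxy)-2-{2-[2-(diethylcarbamoyloxy)-4-methoxy-3-prenylphenyl]-2-hydroxyethoxy}-6-methoxybenzoic acid | OC(=O)c1c(OC)cc(OC(=O)N(CC)CC)cc1OCC(O)c1ccc(OC)c(CC=C(C)C)c1OC(=O)N(CC)CC | intermediate
19 | 1-chloro-N,N,2-trimethylprop-1-en-1-amine | CC(C)=C(Cl)N(C)C | starting material
20 | racemic chloro acid chloride: 2-{2-chloro-2-[2-(diethylcarbamoyloxy)-4-methoxy-3-prenylphenyl]ethoxy}-4-(diethylcarbamoyloxy)-6-methoxybenzoyl chloride | ClC(=O)c1c(OC)cc(OC(=O)N(CC)CC)cc1OCC(Cl)c1ccc(OC)c(CC=C(C)C)c1OC(=O)N(CC)CC | intermediate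
21 | (3R)-3-[2-(diethylcarbamoyloxy)-4-methoxy-3-prenylphenyl]-5-methoxy-4-oxochroman-7-yl N,N-diethylcarbamate | COc1cc(OC(=O)N(CC)CC)cc2c1C(=O)[C@H](c1ccc(OC)c(CC=C(C)C)c1OC(=O)N(CC)CC)CO2 | intermediate
22 | diisobutylaluminium alkoxide of the (3R)-isoflavan-4-ol bis-carbamate (both C4 epimers) | COc1cc(OC(=O)N(CC)CC)cc2c1C(O[Al](CC(C)C)CC(C)C)[C@H](c1ccc(OC)c(CC=C(C)C)c1OC(=O)N(CC)CC)CO2 | intermediate (not isolated)
23 | (3R)-3-[2-(diethylcarbamoyloxy)-4-methoxy-3-prenylphenyl]-5-methoxychroman-7-yl N,N-diethylcarbamate | COc1cc(OC(=O)N(CC)CC)cc2c1C[C@H](c1ccc(OC)c(CC=C(C)C)c1OC(=O)N(CC)CC)CO2 | intermediate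
24 | (3R)-3-[2-hydroxy-4-methoxy-3-(3-methylbut-2-en-1-yl)phenyl]-5-methoxy-3,4-dihydro-2H-chromen-7-ol | COc1cc(O)cc2c1C[C@H](c1ccc(OC)c(CC=C(C)C)c1O)CO2 | target

**Summary**

Total step count: 12. Longest linear sequence: 10 (steps 1–3, then 6–12); steps 4–5 form the ring-A branch.

Steps most likely to fail:

1. Step 10. What may go wrong: oligomerisation or benzylic homocoupling in place of ring closure, or poor facial selectivity at nickel in the cyclic transition state. Fallback from 15, using known chemistry: the same C3–C4 bond is made by an N-heterocyclic-carbene-catalysed intramolecular crossed benzoin reaction (achiral N-mesityl bicyclic triazolium chloride, DBU, THF, rt), the aldehyde carbon adding as an acyl anion equivalent to the ketone, to give racemic 3-hydroxyisoflavanone bis-carbamate F1. SmI2 in THF/MeOH at −78 °C cleaves the α-ketol C–O bond to give racemic isoflavanone bis-carbamate F2. Asymmetric transfer hydrogenation under dynamic kinetic resolution (RuCl(p-cymene)[(R,R)-TsDPEN], HCO2H/Et3N, 40 °C; C3 epimerises through the enol while one epimer is reduced, the (R,R) catalyst being expected to give the 4R alcohol) should give cis-(3R,4R)-isoflavan-4-ol bis-carbamate F3. F3 is deoxygenated with Et3SiH/BF3·OEt2 as in the second stage of step 11 and comes back to the route at 23.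

2. Step 11. What may go wrong: loss of C3 configuration by E1 loss of the C3 proton from the C4 cation (or a 1,2-hydride shift) and reduction of the resulting achiral species, or acid attack on the prenyl group. Fallback from 21: reduction with i-Bu2AlH alone and work-up gives the isolated (3R)-isoflavan-4-ol bis-carbamate F4 (C4 epimers). 1,1'-Thiocarbonyldiimidazole with DMAP in CH2Cl2 gives the O-(imidazol-1-ylthiocarbonyl) derivative F5. Bu3SnH/AIBN in toluene at 80 °C (Barton–McCombie deoxygenation) removes the oxygen through a C4 radical, not a cation, and comes back at 23.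

3. Step 3. What may go wrong: deprotonation of the benzylic-allylic CH2 of the prenyl group in competition with ring lithiation, followed by carbamoyl transfer. Fallback from 3, replacing steps 2 and 3: NBS in MeCN at 0 °C brominates para to OMe to give 2-bromo-5-methoxyphenyl N,N-diethylcarbamate F6. LiN(i-Pr)2 in THF at −78 °C removes the proton between the two oxygens, and 4 gives 6-bromo-3-methoxy-2-prenylphenyl N,N-diethylcarbamate F7. Bromine–lithium exchange with n-BuLi at −78 °C, which needs no strong base in prolonged contact with the prenyl CH2, and acylation with 7 come back at 10.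

**Further compounds**

F1 | step 10 | racemic 3-[2-(diethylcarbamoyloxy)-4-methoxy-3-prenylphenyl]-3-hydroxy-5-methoxy-4-oxochroman-7-yl N,N-diethylcarbamate | COc1cc(OC(=O)N(CC)CC)cc2c1C(=O)C(O)(c1ccc(OC)c(CC=C(C)C)c1OC(=O)N(CC)CC)CO2
F2 | step 10 | racemic 3-[2-(diethylcarbamoyloxy)-4-methoxy-3-prenylphenyl]-5-methoxy-4-oxochroman-7-yl N,N-diethylcarbamate | COc1cc(OC(=O)N(CC)CC)cc2c1C(=O)C(c1ccc(OC)c(CC=C(C)C)c1OC(=O)N(CC)CC)CO2
F3 | step 10 | (3R,4R)-3-[2-(diethylcarbamoyloxy)-4-methoxy-3-prenylphenyl]-4-hydroxy-5-methoxychroman-7-yl N,N-diethylcarbamate (cis) | COc1cc(OC(=O)N(CC)CC)cc2c1[C@H](O)[C@H](c1ccc(OC)c(CC=C(C)C)c1OC(=O)N(CC)CC)CO2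
F4 | step 11 | (3R)-3-[2-(diethylcarbamoyloxy)-4-methoxy-3-prenylphenyl]-4-hydroxy-5-methoxychroman-7-yl N,N-diethylcarbamate (C4 epimers) | COc1cc(OC(=O)N(CC)CC)cc2c1C(O)[C@H](c1ccc(OC)c(CC=C(C)C)c1OC(=O)N(CC)CC)CO2
F5 | step 11 | (3R)-3-[2-(diethylcarbamoyloxy)-4-methoxy-3-prenylphenyl]-4-[(imidazol-1-ylthiocarbonyl)oxy]-5-methoxychroman-7-yl N,N-diethylcarbamate (C4 epimers) | COc1cc(OC(=O)N(CC)CC)cc2c1C(OC(=S)n1ccnc1)[C@H](c1ccc(OC)c(CC=C(C)C)c1OC(=O)N(CC)CC)CO2
F6 | step 3 | 2-bromo-5-methoxyphenyl N,N-diethylcarbamate | CCN(CC)C(=O)Oc1cc(OC)ccc1Br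
F7 | step 3 | 6-bromo-3-methoxy-2-(3-methylbut-2-en-1-yl)phenyl N,N-diethylcarbamate | CCN(CC)C(=O)Oc1c(Br)ccc(OC)c1CC=C(C)C
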